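In a one-step world the starting complex meets incoming ligand that never runs down, so each portion fades at one steady rate and the flask ends full of complex with one exchanged; you can test that world against these flasks.

| setting | south-west | north | east | alpha | theta | zeta | gamma | beta | epsilon |
|---|---|---|---|---|---|---|---|---|---|
| starting complex | 0.0042 M (in portions, 3) | 0.019 M (in portions, 3) | 0.069 M (in portions, 3) | 0.040 M (in portions, 3) | 0.020 M (in portions, 3) | 0.012 M (in portions, 3) | 0.010 M (in portions, 3) | 0.060 M (in portions, 3) | 0.0050 M (in portions, 3) |
| incoming ligand | 0.024 M | 0.024 M | 0.024 M | 0.0240 M | 0.0240 M | 0.0240 M | 0.0240 M | 0.0240 M | 0.0240 M |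
| remark | run made earlier; portions every 15 h | run made earlier; portions every 15 h | run made earlier; portions every 15 h | the portions of starting complex follow each other after 15 h, the first at the start | the portions of starting complex follow each other after 15 h, the first at the start | the portions of starting complex follow each other after 15 h, the first at the start | the portions of starting complex follow each other after 15 h, the first at the start | the portions of starting complex follow each other after 15 h, the first at the start | the portions of starting complex follow each other after 15 h, the first at the start |
| time |  |  |  | 50 h | 50 h | 50 h | 50 h | 50 h | 50 h |

- south-west (time / h: complex with one exchanged / %, starting complex / %): 4.00: 10.4, 13.0; 10.0: 6.6, 2.5; 20.0: 16.7, 11.7; 48.0: 30.5, 2.8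
- north (time / h: complex with one exchanged / %, starting complex / %): 6.00: 10.8, 6.7; 20.0: 22.9, 14.2; 30.0: 29.1, 4.9; 48.0: 50.7, 11.0
- east (time / h: complex with one exchanged / %, starting complex / %): 4.00: 9.4, 16.2; 10.0: 13.2, 5.1; 20.0: 22.4, 23.0; 48.0: 29.1, 28.2

(readings scatter by 1 percentage point)



- the flasks put in order of amount of complex with one exchanged, in percent of the starting complex charged, best first, at 50 h (alpha / theta / zeta / gamma / beta / epsilon)
- the amount of complex with one exchanged, in percent of the starting complex charged of the flask you put first, at 50 h
- the amount of complex with one exchanged, in percent of the starting complex charged of the flask you put last, at 50 h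

Start with the rate. In the south-west run, where the ligand far exceeds a portion (pseudo-first-order), the reading y of starting complex is 13.0% of the whole charge at t = 4.00 h, so with n portions the rate constant k of the first portion's fading reads

k = ln(1/(n·y))/t = 0.235 /h

and the half-life read from it, 2.95 h, is shorter than the interval between portions.

Now go round again and hold that quick start against the east run. There the readings of complex with one exchanged show 9.4% after the first 4.00 h, but a gain of only 6.7 percentage points over the last 28.0 h, so as read the rate per hour has slowed by a factor of

S = 9.82.

In the east run the reading of starting complex stands higher at 48.0 h than at 4.00 h, so I lay the slowing on the ligand, the limiting reagent there. Each exchange takes one ligand, which gives a ceiling C = cX/cM, the charged incoming ligand over the charged starting complex, and at 48.0 h the reading y of complex with one exchanged in the east run stands at this share of it, the fill F: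

C = 34.8%, F = y/C = 83.7%.

My own reckoning for beta, with its ceiling of 40.0% and the fill taken over from the east run, is 33.5%.

The forecast gives theta > zeta > alpha > gamma > beta > epsilon, with 51% first and 32% last, and says: “The middle and bottom placings are close.”

The flask gives theta > zeta > gamma > alpha > epsilon > beta, from 51.9% down to 33.3%, so beta comes last at 33.3%, under epsilon at 35.4%.

    complex with one exchanged + incoming ligand ⇌ leaving ligand + complex with two exchanged (K = 0.490, k = 0.00240 /M/s)
    starting complex + incoming ligand ⇌ leaving ligand + complex with one exchanged (K = 14.0, k = 0.00230 /M/s)
    starting complex ⇌ dormant form (K = 1.90, k = 2.20 × 10⁻⁵ /s)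

Left ten times as long, beta stands at 32.9%, hardly moved. The fill of beta at 50.0 h comes to 83.2%. For the same flask as beta with 0.0096 M of incoming ligand, the ceiling is 16.0% and the fill read from the east run gives 13.4%, while that flask holds 14.8% of complex with one exchanged.

The runs were generated by integration on assumed constants.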